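## Structural features

The target 26 is a tetracyclic depsidone. Aromatic ring A (A1 OMe, A2 H, A3 CH3, A4 acyl carbon, A5 ether O, A6 CH2OH) and the fully substituted aromatic ring B (B1 ether O, B2 ester O, B3 CH3, B4 OH, B5 lactone carbonyl, B6 lactol carbon) are joined twice: by the A5–O–B1 diaryl ether and by the A4–C(=O)–O–B2 ester. These two links close the seven-membered lactone ring C, and a five-membered hydroxyphthalide ring D is fused to ring B at B5/B6. The only stereocentre is the lactol carbon on B6 (R); it has no neighbouring stereocentre and can epimerise by ring opening to the formyl carboxylic acid. The fragile groups are the aryl ester of ring C (base, nucleophiles), the lactol, the A6 benzylic alcohol flanked by two oxygens (ionisation, hydrogenolysis) and the B4 phenol para to the B1 ether oxygen (oxidation). The real difficulty is the diaryl ether: A5 lies between A4 and A6 and B1 between B2 and B6, so both carbons are doubly ortho-substituted and a coupling between two arenes is badly hindered. The second difficulty is fixing a labile acetal-type stereocentre in one configuration. The key step exploits the 1,3-relation of the A1 and A5 oxygens about A6 together with the carboxyl carbon on A4: ring A is the dehydro form of a 2-substituted 4-carboxycyclohexane-1,3-dione. A5 can therefore be a non-aromatic carbonyl carbon that accepts the B1 phenol while the B2 ester already holds the two halves together.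

## Logic of the disconnections

26 ⇒ 25. The three O–CH2Ph bonds are cut (acetal oxygen on B6, phenol oxygen on B4, A6–CH2–O). As an acetal the stereocentre is fixed, and a benzyl cap can be removed without breaking the C–O bond of the stereocentre and without acid or base. One operation then frees all three hydroxyls. The forward step must be neutral, aprotic and short, and must cleave PhCH2–O in preference to the ring A benzylic C–O bond and the phthalide C–O bond.

25 ⇒ 24. The exocyclic acetal C–O bond at B6 is cut. Because the lactol of 24 racemises through its open form, all of the racemate can be funnelled into one acetal by a chiral acid, so no stereochemistry has to be carried earlier. The forward step demands facial discrimination at a planar, ion-paired phthalidyl cation and a product that does not re-ionise.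

24 ⇒ 22 (through 23). The lactol C–O bond of ring D is opened to a B6 formyl group and a B5 carboxyl, the latter masked as an allyl ester. The open ester–aldehyde form withstands the acid, oxidant and base of the preceding steps, and the allyl group leaves under zerovalent palladium without acid or base. The scavenger must be neither an amine (it would condense with the formyl acid) nor a hydride donor.

22 ⇒ 21. The A1 O–CH3 bond is cut. The A1 oxygen emerges from the aromatisation as the only free phenol, so no selectivity problem arises. The base must spare the ring C aryl ester.

21 ⇒ 20. Two hydrogens are returned to A2 and A3, giving up the aromaticity of ring A. This is what allows A5 to be a non-aromatic sp2 carbon when the ether is made; the sp3 centres A3 and A4 are transient. The forward dehydrogenation must spare two benzyl ethers and an aldehyde. It is also the reason B4 is capped: a free B4 phenol para to the B1 ether would be a hydroquinone monoether, open to oxidation.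

20 ⇒ 19 (key disconnection). The A5–O(B1) bond is cut, which opens ring C. The hindered ether bond is made by addition–elimination at a dione carbonyl carbon instead of at an arene, and the B2 ester tether decides which of the two dione carbonyls reacts. One step gives the whole tricyclic core. The forward step needs acid, removal of water, and conditions mild enough for a β-keto aryl ester, a catechol monoester and a 2-(alkoxymethyl)-1,3-dione. The structure of 19 is kept as drawn; what is changed is how it is reached.

19 ⇒ 17 + 11 (through 18). The acyl C–O(B2) bond is cut. The free β-keto acid cannot be handled, so the acyl group is delivered as an acylketene from a tert-butyl ester, which fragments at a lower temperature than a methyl ester. No protecting group is placed on B1: its hydroxyl is tied to the B6 formyl group by a hydrogen bond, and the B2 hydroxyl is the free, more acidic one. This saves two steps; the forward step must place the acyl group on B2 only.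

17 ⇒ 15 (through 16). The A6–CH2 bond is cut. The side chain cannot be built into the annulation partners, because a β-alkoxy ketone eliminates under the basic ring-forming conditions, and the dione enolate would react with a chloromethyl ether at oxygen. The bond is therefore made on the finished dione through its silyl enol ether under a Lewis acid, where C-alkylation is the irreversible outcome.

15 ⇒ 12 + 13 (through 14). The A3–A4 bond (conjugate addition) and the A1–A6 bond (ester condensation) are cut. Both components are simple and the A4 carboxyl arrives as the tert-butyl ester needed later. The forward annulation must keep that ester intact.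

11 ⇒ 9 (through 10). The B6–CHO bond is cut. B6 is the last free position of ring B, ortho to the B1 hydroxyl, so regiochemistry is not in question. The forward step must formylate a crowded position next to an ester without cleaving the benzyl ether.

9 ⇒ 7 (through 8) and 7 ⇒ 5 (through 6). The B1–O bond is traced back to a formyl group (aryl migration to oxygen), and that formyl C–C bond is cut in turn. The B2 hydroxyl directs the formyl group to the only free ortho position, so the B1 oxygen enters regiospecifically. The oxidation must stop at the catechol.

5 ⇒ 3 (through 4) ⇒ 2 ⇒ 1. The B4 O–benzyl, B2 O–silyl and carboxyl O–allyl bonds are cut. The two phenols of 1 differ (one is chelated to the carboxyl, one is free), which allows a temporary silyl group on B2 and a lasting benzyl group on B4. The benzylation has to run under neutral conditions so that the silyl group neither leaves nor migrates.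

## Other disconnections considered

In this section "compound A1", "compound A2" and so on are compounds of the alternatives; "position A1" and so on are atoms of ring A.

Alternative 1: Ring A is cut at the bonds between positions A1/A6 and positions A4/A5, so that it is assembled on the diaryl ether oxygen by a Danheiser benzannulation.
- Forward step: heating 3-methylcyclobut-2-en-1-one (compound A1) with the aryl ynol ether (compound A2) should open the cyclobutenone to a vinylketene, add it to the electron-rich alkyne, open again to a dienylketene and close by 6π electrocyclisation to the phenol (compound A3).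
- In favour: the hindered ether oxygen is attached to an sp carbon before ring A exists. The polarity of the ynol ether fixes the substituent pattern. Ring A arrives aromatic with its A1 hydroxyl free for methylation, so no dehydrogenation is needed in the presence of benzylic ethers; on this point the alternative is better than the chosen plan.
- Against: compound A3 has no carbon at position A4. A carboxyl would have to be introduced there afterwards, between a methyl group and an aryloxy group, in competition with position A2, which is activated to a similar degree. Ring C must then still be closed by a separate seven-membered lactonisation. The ynol ether compound A2 has to be made on a fully substituted ring B that carries an ester and an acetal, and it must survive the heating.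
- Comparison: both plans avoid an ether coupling at a hindered arene carbon and are equal on that point. The chosen plan brings the A4 carboxyl in as the tether and closes ring C in the ether-forming step, with site selectivity by geometry; the alternative leaves a regiochemically open C–C bond formation and a lactonisation for later. The step count should be equal or somewhat higher for the alternative.

Alternative 2: Ring D is cut at the bond from B5 to the lactone carbonyl and at the carbonyl–oxygen bond.
- Forward step: Pd(OAc)2 with a chiral bisphosphine under CO (reduced in the flask to zerovalent palladium) should insert into the B5–Br bond of the depsidone bromo aldehyde (compound A4) and take up CO. The acylpalladium species would then be captured by one enantiomer of the rapidly exchanging benzyl hemiacetal of the B6 aldehyde, giving the (R) benzyl acetal (compound A5, the same structure as 25).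
- In favour: lactone carbonyl, ring D and stereocentre would arise in one step. No allyl ester and no isolated lactol are needed, and the bromide is a robust spectator through the earlier chemistry. In the endgame this is one step where the chosen plan uses two, which is a point for the alternative.
- Against: oxidative addition would take place at a hexasubstituted arene between a benzyloxy and a formyl group. Enantio-determining C–O bond formation from a hemiacetal at acylpalladium has no close analogy. Benzyl alcohol can also intercept the acyl complex to give the open benzyl ester, which would cyclise without control.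
- Comparison: the alternative answers the stereochemical question, not the ring C question, so it competes with step 14 and not with the key step. Both stereo-setting steps are unproven; the acid-catalysed acetalisation of the chosen plan has closer analogies and leaves a separation-based fallback from the same intermediate.

Alternative 3: The ether bond at position A5 and the bond from position A6 to its side-chain carbon are cut together.
- Forward step: CsF under CO2 should generate the aryne between positions A5 and A6 from the silyl triflate (compound A6). The phenoxide of the ring B phenol (compound A7) would add at position A5, and the aryl anion at position A6 would be trapped by CO2 to give the diaryl ether acid (compound A8).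
- In favour: the hindered ether forms at an aryne carbon without metal and without an ortho penalty, which makes the alternative the equal of the chosen plan in the way the ether bond is made. It is convergent, and ring A is aromatic and already methylated; needing no dehydrogenation, it is better on that point.
- Against: the aryne is flanked by a methoxy group on one side and an ester on the other, which direct the nucleophile in opposite senses, so the regiochemistry rests on the methoxy group dominating. The aryl anion may be protonated before CO2 reaches it. The new carboxyl is at the wrong oxidation level and must be reduced selectively in the presence of two esters. Ring C must be closed afterwards by a separate lactonisation after removal of two allyl groups, and compound A6 itself needs several steps.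
- Comparison: in the chosen plan the tether decides the site of ether formation and closes ring C at once; here the site depends on aryne polarisation and ring C costs further steps. The chosen plan pays with two transient sp3 centres and a dehydrogenation. Overall length should be similar, the alternative being shorter before the union and longer after it.

Key step: step 10

Assumptions and remarks on the chemistry
- The lactol stereocentre of 26 is configurationally labile through ring–chain tautomerism; the route fixes it as acetal 25, releases it under neutral aprotic conditions, and 26 is to be kept cold, dry and free of acid and base.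
- The sense of induction in step 14 cannot be predicted; the enantiomer of the catalyst that proves to give the (R) acetal is used.
- Racemic compounds 15–21 are drawn as one enantiomer (trans at A3/A4). The descriptors of 19 and 20 agree with each other and with a trans relation, and the acetal descriptor of 25 and 26 corresponds to R, so no structure needs correction.
- Acid 1 is bought; it is the carboxylation product of 2-methylresorcinol.

## Route

Step 1
Reactants: 1 2,4-dihydroxy-3-methylbenzoic acid
Product: 2 allyl 2,4-dihydroxy-3-methylbenzoate
Conditions: allyl bromide, KHCO3, DMF, rt to 40 °C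
Reagents that add atoms: allyl bromide, C=CCBr
Why: SN2 alkylation of the carboxylate; hydrogen carbonate deprotonates only the acid, so both phenols should stay free.

Step 2
Reactants: 2 allyl 2,4-dihydroxy-3-methylbenzoate
Product: 3 allyl 4-[(tert-butyldimethylsilyl)oxy]-2-hydroxy-3-methylbenzoate
Conditions: TBSCl (1.05 equiv), imidazole, CH2Cl2, 0 °C
Reagents that add atoms: tert-butyldimethylsilyl chloride, CC(C)(C)[Si](C)(C)Cl
Why: Silylation of the free hydroxyl para to the ester (the later B2 oxygen); the other hydroxyl is hydrogen-bonded to the ester carbonyl and flanked on both sides, so it should not react with one equivalent.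

Step 3
Reactants: 3 allyl 4-[(tert-butyldimethylsilyl)oxy]-2-hydroxy-3-methylbenzoate
Product: 5 allyl 2-(benzyloxy)-4-hydroxy-3-methylbenzoate, via silyl ether 4 (not isolated)
Conditions: BnOH, PPh3, DIAD, THF, 0 °C to rt; then Bu4NF, AcOH, THF, 0 °C
Reagents that add atoms: benzyl alcohol, OCc1ccccc1
Why: Mitsunobu etherification benzylates the chelated phenol (the later B4 oxygen) under neutral conditions that leave the aryl silyl ether in place; buffered fluoride then frees the B2 hydroxyl without touching the allyl ester.

Step 4
Reactants: 5 allyl 2-(benzyloxy)-4-hydroxy-3-methylbenzoate
Product: 7 allyl 2-(benzyloxy)-5-formyl-4-hydroxy-3-methylbenzoate, via benzylic alcohol 6 (not isolated)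
Conditions: (CH2O)n, MgCl2, Et3N, MeCN, reflux; dilute HCl work-up
Reagents that add atoms: formaldehyde (as paraformaldehyde), C=O
Why: Magnesium phenoxide-directed ortho-formylation: formaldehyde is delivered inside the magnesium chelate to the only free ortho position, and alkoxide 6 is oxidised in the flask by hydride transfer to a second formaldehyde.

Step 5
Reactants: 7 allyl 2-(benzyloxy)-5-formyl-4-hydroxy-3-methylbenzoate
Product: 9 allyl 2-(benzyloxy)-4,5-dihydroxy-3-methylbenzoate, via aryl formate 8 (not isolated)
Conditions: mCPBA (1.1 equiv), CH2Cl2, 0 °C to rt; then MeOH, Et3N (cat.), 0 °C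
Reagents that add atoms: 3-chloroperoxybenzoic acid, OOC(=O)c1cccc(Cl)c1
Why: Baeyer–Villiger (Dakin-type) oxidation: the electron-rich aryl group (ortho-hydroxy, para-benzyloxy) migrates to oxygen, and mild methanolysis of formate 8 should give the catechol, which introduces the B1 oxygen.

Step 6
Reactants: 9 allyl 2-(benzyloxy)-4,5-dihydroxy-3-methylbenzoate
Product: 11 allyl 2-(benzyloxy)-6-formyl-4,5-dihydroxy-3-methylbenzoate, via chloro(methoxy)methyl arene 10 (not isolated)
Conditions: Cl2CHOMe, TiCl4, CH2Cl2, −78 to −20 °C; then 1 M HCl
Reagents that add atoms: dichloromethyl methyl ether, COC(Cl)Cl; water, O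
Why: Rieche formylation: the titanium catecholate directs the chloro(methoxy)methyl cation to the one remaining ring position, ortho to the B1 oxygen, and hydrolysis of 10 gives the aldehyde. This reagent is known to formylate positions between an oxygen substituent and an ester, and the low temperature should protect the benzyl ether that is chelated to the ester.

Step 7
Reactants: 12 tert-butyl acetoacetate; 13 methyl (E)-crotonate
Product: 15 tert-butyl rac-trans-2-methyl-4,6-dioxocyclohexane-1-carboxylate (enol form), via Michael adduct 14 (not isolated)
Conditions: KOt-Bu, t-BuOH, reflux; then cold dilute HCl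
Reagents that add atoms: none
Why: Michael–Claisen annulation: conjugate addition of the acetoacetate enolate forms A3–A4, and Dieckmann-type acylation of the methyl ketone by the methyl ester forms A1–A6 while the tert-butyl ester is retained. The trans isomer should result from equilibration at the acidic A4 position; both centres disappear in step 11.

Step 8
Reactants: 15 tert-butyl rac-trans-2-methyl-4,6-dioxocyclohexane-1-carboxylate
Product: 17 tert-butyl rac-trans-3-[(benzyloxy)methyl]-2-hydroxy-6-methyl-4-oxocyclohex-2-ene-1-carboxylate, via trimethylsilyl enol ether 16 (not isolated)
Conditions: HMDS, imidazole (cat.), CH2Cl2, 40 °C, evaporate; then BnOCH2Cl (1.05 equiv), ZnBr2 (5 mol %), CH2Cl2, −20 to 0 °C; aq. NaH2PO4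
Reagents that add atoms: benzyl chloromethyl ether, ClCOCc1ccccc1
Why: Lewis-acid-promoted alkylation of a silyl enol ether by an α-chloro ether (Mukaiyama-type alkoxymethylation). The neutral enol ether reacts at carbon, and any O-alkylated mixed acetal re-ionises under ZnBr2, so the C–C bonded product should be the sink; this avoids the O-alkylation expected of the dione enolate.

Step 9
Reactants: 17 tert-butyl rac-trans-3-[(benzyloxy)methyl]-2-hydroxy-6-methyl-4-oxocyclohex-2-ene-1-carboxylate; 11 allyl 2-(benzyloxy)-6-formyl-4,5-dihydroxy-3-methylbenzoate
Product: 19 B2 aryl ester of the dione acid (the free B1 phenol precursor of the key step), via acylketene 18 (not isolated)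
Conditions: PhMe, 110 °C, N2 sweep to remove t-BuOH, 17 in slight excess
Reagents that add atoms: none
Why: Thermal loss of tert-butanol from the β-keto tert-butyl ester gives acylketene 18, which adds the phenol (acylketene transesterification). The B2 hydroxyl is free and the more acidic one, whereas the B1 hydroxyl is tied to the ortho formyl group by a hydrogen bond. Because aryl β-keto esters can re-form the acylketene at this temperature, the outcome should settle on the B2 ester, which keeps that hydrogen bond.

Step 10
Reactants: 19 B2 aryl ester with free B1 phenol and enolised dione
Product: 20 tetrahydrodepsidone with ring A as a 3-aryloxycyclohex-2-enone (rac-trans)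
Conditions: TsOH·H2O (10 mol %), PhH, reflux, 4 Å MS in a Soxhlet, 0.02 M
Reagents that add atoms: none
Why: This is an acid-catalysed vinylogous esterification of a cyclohexane-1,3-dione by a phenol, run intramolecularly; the closest known reactions are the acid-catalysed formations of 3-alkoxy- and 3-aryloxycyclohex-2-enones from cyclohexane-1,3-diones. Protonation of the enolised dione on the A1 carbonyl oxygen gives a 1,3-dihydroxyallyl cation with termini A1 and A5; the B1 hydroxyl adds at A5, and loss of water from the hemiketal leaves the A5–O–B1 enol ether conjugated with the A1 carbonyl, the sieves making the condensation irreversible. Ring C closes in the 7-exo-trig mode. No stereocentre is formed; the trans A3/A4 centres are carried along and erased in step 11. Site selectivity between the two dione carbonyls comes from the tether, since a B1 oxygen held through B2–O–C(=O)–A4 can reach A5 but not A1. Attack through oxygen and not carbon is secured because both positions ortho to B1 (B2, B6) and the para position (B4) are substituted. Acyl migration from B2 to B1 is disfavoured by the hydrogen bond from the B1 hydroxyl to the B6 formyl group. Working at 80 °C with little acid should also hold back retro-acylketene cleavage and loss of benzyl alcohol from the A6 side chain.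

Step 11
Reactants: 20 tetrahydrodepsidone
Product: 21 depsidone phenol (ring A aromatic, A1 OH)
Conditions: DDQ (1.1 equiv), 1,4-dioxane, 80 °C
Reagents that add atoms: none
Why: Quinone dehydrogenation: enolisation, hydride abstraction at A3 and loss of the A2 proton give a cyclohexadienone that tautomerises through its acidic A4–H to the A1 phenol. Ring B is deactivated by the formyl and ester groups and its B4 oxygen is capped, so it should not be oxidised.

Step 12
Reactants: 21 depsidone phenol
Product: 22 depsidone methyl ether (A1 OMe, B5 allyl ester, B6 formyl)
Conditions: MeI, K2CO3, DMF, 0 °C to rt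
Reagents that add atoms: iodomethane, CI
Why: Williamson methylation of the only free phenol, which is para to the ring C carbonyl and therefore acidic; carbonate in an aprotic solvent is a base that aryl esters of this kind and aryl aldehydes tolerate.

Step 13
Reactants: 22 depsidone methyl ether
Product: 24 racemic lactol (ring D closed), via formyl acid 23 (not isolated)
Conditions: Pd(PPh3)4 (5 mol %), TolSO2Na, THF–H2O, rt; then dilute HCl to pH 3
Reagents that add atoms: none
Why: Tsuji–Trost deallylation: zerovalent palladium ionises the allyl ester and the sulfinate captures the allyl group as a sulfone; this scavenger is neither basic nor an amine and cannot condense with the aldehyde. The liberated ortho-formyl acid 23 closes to the hydroxyphthalide, formed as a racemate.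

Step 14
Reactants: 24 racemic lactol
Product: 25 (R)-benzyl acetal of the depsidone (tribenzyl compound)
Conditions: BnOH (3 equiv), 3,3′-bis(2,4,6-triisopropylphenyl)-1,1′-binaphthyl-2,2′-diyl hydrogen phosphate (10 mol %, antipode chosen for the (R) acetal), 5 Å MS, PhMe, 0 °C
Reagents that add atoms: benzyl alcohol, OCc1ccccc1
Why: Proposed new method: the phosphoric acid should ionise the lactol (directly to the phthalidyl oxocarbenium ion, or through the open formyl acid and its benzyl hemiacetal), and the chiral phosphate, hydrogen-bonded to benzyl alcohol, should deliver it to one face, so that both lactol enantiomers converge on the (R) acetal (dynamic kinetic asymmetric transformation); the closest known reaction types are chiral phosphoric acid-catalysed enantioselective O,O- and N,O-acetalisations through such ion pairs and the catalytic acylative dynamic kinetic resolution of 3-hydroxyphthalides.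

Step 15
Reactants: 25 (R)-benzyl acetal
Product: 26 target, (R)-lactol
Conditions: H2 (1 atm), Pd/C, EtOAc, rt, stopped at full conversion
Reagents that add atoms: none
Why: Hydrogenolysis cleaves the three O–CH2Ph bonds; the bond between the acetal oxygen and the stereocentre is not touched, so the R configuration is retained, and the neutral aprotic medium keeps the liberated lactol closed. The crowded ring A benzylic C–O bond should adsorb poorly on the catalyst and survive.

## Compound list

1 | 2,4-dihydroxy-3-methylbenzoic acid | Cc1c(O)ccc(C(=O)O)c1O | starting material
2 | allyl 2,4-dihydroxy-3-methylbenzoate | Cc1c(O)ccc(C(=O)OCC=C)c1O | intermediate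
3 | allyl 4-[(tert-butyldimethylsilyl)oxy]-2-hydroxy-3-methylbenzoate | Cc1c(O[Si](C)(C)C(C)(C)C)ccc(C(=O)OCC=C)c1O | intermediate
4 | allyl 2-(benzyloxy)-4-[(tert-butyldimethylsilyl)oxy]-3-methylbenzoate (not isolated) | Cc1c(O[Si](C)(C)C(C)(C)C)ccc(C(=O)OCC=C)c1OCc1ccccc1 | intermediate
5 | allyl 2-(benzyloxy)-4-hydroxy-3-methylbenzoate | Cc1c(O)ccc(C(=O)OCC=C)c1OCc1ccccc1 | intermediate
6 | allyl 2-(benzyloxy)-4-hydroxy-5-(hydroxymethyl)-3-methylbenzoate, as magnesium alkoxide (not isolated) | Cc1c(O)c(CO)cc(C(=O)OCC=C)c1OCc1ccccc1 | intermediate
7 | allyl 2-(benzyloxy)-5-formyl-4-hydroxy-3-methylbenzoate | Cc1c(O)c(C=O)cc(C(=O)OCC=C)c1OCc1ccccc1 | intermediate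
8 | allyl 2-(benzyloxy)-5-(formyloxy)-4-hydroxy-3-methylbenzoate (not isolated) | Cc1c(O)c(OC=O)cc(C(=O)OCC=C)c1OCc1ccccc1 | intermediate
9 | allyl 2-(benzyloxy)-4,5-dihydroxy-3-methylbenzoate | Cc1c(O)c(O)cc(C(=O)OCC=C)c1OCc1ccccc1 | intermediate
10 | allyl 2-(benzyloxy)-6-[chloro(methoxy)methyl]-4,5-dihydroxy-3-methylbenzoate, titanium-bound (not isolated) | Cc1c(O)c(O)c(C(Cl)OC)c(C(=O)OCC=C)c1OCc1ccccc1 | intermediate
11 | allyl 2-(benzyloxy)-6-formyl-4,5-dihydroxy-3-methylbenzoate (ring B: 4-OH = B2, 5-OH = B1, 6-CHO = B6) | Cc1c(O)c(O)c(C=O)c(C(=O)OCC=C)c1OCc1ccccc1 | intermediate
12 | tert-butyl acetoacetate | CC(=O)CC(=O)OC(C)(C)C | starting material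
13 | methyl (E)-crotonate | C/C=C/C(=O)OC | starting material
14 | 1-tert-butyl 5-methyl 2-acetyl-3-methylpentanedioate, diastereomer mixture (not isolated) | COC(=O)CC(C)C(C(C)=O)C(=O)OC(C)(C)C | intermediate
15 | tert-butyl rac-trans-2-methyl-4,6-dioxocyclohexane-1-carboxylate, enol form, one enantiomer drawn | O=C1C[C@H](C)[C@@H](C(=O)OC(C)(C)C)C(O)=C1 | intermediate
16 | trimethylsilyl enol ether of 15, regioisomer mixture, one drawn (not isolated) | O=C1C[C@H](C)[C@@H](C(=O)OC(C)(C)C)C(O[Si](C)(C)C)=C1 | intermediate
17 | tert-butyl rac-trans-3-[(benzyloxy)methyl]-2-hydroxy-6-methyl-4-oxocyclohex-2-ene-1-carboxylate, one enantiomer drawn | O=C1C[C@H](C)[C@@H](C(=O)OC(C)(C)C)C(O)=C1COCc1ccccc1 | intermediate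
18 | racemic acylketene: 2-[(benzyloxy)methyl]-3-hydroxy-5-methyl-4-(oxomethylidene)cyclohex-2-en-1-one (not isolated) | O=C=C1[C@@H](C)CC(=O)C(COCc2ccccc2)=C1O | intermediate
19 | allyl 2-(benzyloxy)-6-formyl-5-hydroxy-3-methyl-4-{[rac-trans-3-(benzyloxymethyl)-2-hydroxy-6-methyl-4-oxocyclohex-2-ene-1-carbonyl]oxy}benzoate, one enantiomer drawn | O=C1C[C@H](C)[C@@H](C(=O)Oc2c(C)c(OCc3ccccc3)c(C(=O)OCC=C)c(C=O)c2O)C(O)=C1COCc1ccccc1 | intermediate
20 | rac-trans tetrahydrodepsidone: ring C closed, ring A a 3-aryloxycyclohex-2-enone (A1 C=O, A6 CH2OBn), ring B with B4 OBn, B5 CO2allyl, B6 CHO; one enantiomer drawn | O=C1C[C@H](C)[C@H]2C(=O)Oc3c(C)c(OCc4ccccc4)c(C(=O)OCC=C)c(C=O)c3OC2=C1COCc1ccccc1 | intermediate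
21 | depsidone phenol: ring A aromatic with A1 OH, A3 CH3, A6 CH2OBn; ring B with B4 OBn, B5 CO2allyl, B6 CHO | Oc1cc(C)c2c(c1COCc1ccccc1)Oc1c(c(C)c(OCc3ccccc3)c(C(=O)OCC=C)c1C=O)OC2=O | intermediate
22 | A1 methyl ether of 21 | COc1cc(C)c2c(c1COCc1ccccc1)Oc1c(c(C)c(OCc3ccccc3)c(C(=O)OCC=C)c1C=O)OC2=O | intermediate
23 | B5 carboxylic acid with B6 formyl group, open form (not isolated) | COc1cc(C)c2c(c1COCc1ccccc1)Oc1c(c(C)c(OCc3ccccc3)c(C(=O)O)c1C=O)OC2=O | intermediate
24 | racemic lactol: ring D hydroxyphthalide, A6 CH2OBn, B4 OBn | COc1cc(C)c2c(c1COCc1ccccc1)Oc1c(c(C)c(OCc3ccccc3)c3c1C(O)OC3=O)OC2=O | intermediate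
25 | (R)-benzyl acetal of 24 | COc1cc(C)c2c(c1COCc1ccccc1)Oc1c(c(C)c(OCc3ccccc3)c3c1[C@H](OCc1ccccc1)OC3=O)OC2=O | intermediate
26 | CNP0367167.1, (R)-lactol | COc1cc(C)c2c(c1CO)Oc1c(c(C)c(O)c3c1[C@H](O)OC3=O)OC2=O | target

## Step count and least certain steps

Total step count: 15. Longest linear sequence: 13 steps (steps 1–6 and 9–15, from 1); the dione branch (steps 7 and 8) joins at step 9.

Step 14.
- What may go wrong: poor facial discrimination in a loose ion pair, competition from acetalisation not controlled by the catalyst, and erosion of the product by re-ionisation.
- Fallback (known chemistry, separation of diastereomers): from 24, acid-catalysed acetalisation (camphorsulfonic acid, PhMe, sieves) with (S)-1-phenylethanol gives two diastereomeric acetals separable by chromatography, the (R)-acetal F1 and its epimer F2. F2 is re-equilibrated with the same acid and recycled. Hydrogenolysis of F1 under the conditions of step 15 removes the 1-phenylethyl group together with the two benzyl ethers and returns to the route at 26.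

Step 10 (key step).
- What may go wrong: reversal of the ester linkage through the acylketene, followed by hydrolysis and decarboxylation by the water set free; migration of the acyl group from the B2 to the B1 oxygen before closure, leading to the isomeric ring system; acid-promoted loss of benzyl alcohol from the A6 side chain; sluggish addition of the hydrogen-bonded, electron-poor B1 phenol.
- Fallback (base-mediated addition–elimination on a vinylogous acid chloride, with A5 marked before the ester is made): from 17, PPh3/CCl4 gives the two 3-chloroenones, of which the isomer chlorinated at A5, F3, is separated. CF3CO2H removes the tert-butyl group to give acid F4. Carbodiimide esterification (DCC, DMAP cat., 0 °C) with 11 gives F5. K2CO3 in MeCN then closes ring C by addition of the B1 phenoxide to A5 and loss of chloride, returning at 20. Part of the dione is spent on the wrong chloride, which is the price of not letting the tether choose.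

Step 8.
- What may go wrong: persistent O-alkylation, double alkylation, or ionisation of the product under the Lewis acid (loss of benzyl alcohol) with formation of methylene-bridged dimers.
- Fallback (cross-coupling in place of enol alkylation): from 15, Me3SiCHN2 gives the methyl enol ether F6 (either regioisomer serves, one is drawn). Iodination at A6 (I2, pyridine) gives F7. Stille coupling with tributyl[(benzyloxy)methyl]stannane (Pd2(dba)3, AsPh3, CuI, DMF) gives F8. Dilute HCl in THF hydrolyses the enol ether, returning at 17.

Step 9.
- What may go wrong: acylation at the B1 oxygen or at both oxygens, loss of isobutene with decarboxylation instead of loss of tert-butanol, and capture of the acylketene by the dione enol of a second molecule or by the formyl group.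
- Fallback (thioester activated by a thiophilic silver salt at room temperature, in place of the thermal acylketene): S-tert-butyl 3-oxobutanethioate F9 and 13 give, by the annulation of step 7, the thioester dione F10. Alkoxymethylation as in step 8 gives F11. AgOCOCF3 in THF at rt transfers the acyl group to the B2 hydroxyl of 11, returning at 19.

Step 6.
- What may go wrong: cleavage of the benzyl ether chelated to the ester by TiCl4, and incomplete substitution at the crowded position between hydroxyl and ester.
- Fallback (directed metalation instead of electrophilic substitution): from 9, MOMCl/i-Pr2NEt gives the bis(methoxymethyl) ether F12. TMPMgCl·LiCl in THF magnesiates the position flanked by the ester and a methoxymethoxy group, and DMF gives aldehyde F13. HCl in THF/i-PrOH removes both acetals, returning at 11.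

Step 15.
- What may go wrong: hydrogenolysis of the ring A benzylic C–O bond (leaving a methyl group at A6) or of the phthalide C–O bond, reduction of the lactol through its aldehyde form, and racemisation if the exposure has to be long.
- Fallback (change of order, so that the last hydrogenolysis has only the activated acetal benzyl group to remove): from 24, hydrogenolysis of the two benzyl ethers at the racemic stage gives the racemic triol F14, where over-reduced material can be removed without stereochemical loss. Acetalisation as in step 14 gives the (R)-benzyl acetal F15. Its single O-benzyl group is cleaved under the conditions of step 15 in a short exposure, returning at 26.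

## Further compounds

F1 | step 14 | (R)-acetal of 24 with (S)-1-phenylethanol | COc1cc(C)c2c(c1COCc1ccccc1)Oc1c(c(C)c(OCc3ccccc3)c3c1[C@H](O[C@@H](C)c1ccccc1)OC3=O)OC2=O
F2 | step 14 | (S)-acetal of 24 with (S)-1-phenylethanol | COc1cc(C)c2c(c1COCc1ccccc1)Oc1c(c(C)c(OCc3ccccc3)c3c1[C@@H](O[C@@H](C)c1ccccc1)OC3=O)OC2=O
F3 | step 10 | tert-butyl rac-trans-3-[(benzyloxy)methyl]-2-chloro-6-methyl-4-oxocyclohex-2-ene-1-carboxylate | O=C1C[C@H](C)[C@@H](C(=O)OC(C)(C)C)C(Cl)=C1COCc1ccccc1
F4 | step 10 | rac-trans-3-[(benzyloxy)methyl]-2-chloro-6-methyl-4-oxocyclohex-2-ene-1-carboxylic acid | O=C1C[C@H](C)[C@@H](C(=O)O)C(Cl)=C1COCc1ccccc1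
F5 | step 10 | B2 aryl ester of F4 with 11 | O=C1C[C@H](C)[C@@H](C(=O)Oc2c(C)c(OCc3ccccc3)c(C(=O)OCC=C)c(C=O)c2O)C(Cl)=C1COCc1ccccc1
F6 | step 8 | tert-butyl rac-trans-4-methoxy-6-methyl-2-oxocyclohex-3-ene-1-carboxylate | COC1=CC(=O)[C@H](C(=O)OC(C)(C)C)[C@@H](C)C1
F7 | step 8 | tert-butyl rac-trans-3-iodo-4-methoxy-6-methyl-2-oxocyclohex-3-ene-1-carboxylate | COC1=C(I)C(=O)[C@H](C(=O)OC(C)(C)C)[C@@H](C)C1
F8 | step 8 | tert-butyl rac-trans-3-[(benzyloxy)methyl]-4-methoxy-6-methyl-2-oxocyclohex-3-ene-1-carboxylate | COC1=C(COCc2ccccc2)C(=O)[C@H](C(=O)OC(C)(C)C)[C@@H](C)C1
F9 | step 9 | S-tert-butyl 3-oxobutanethioate | CC(=O)CC(=O)SC(C)(C)C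
F10 | step 9 | S-tert-butyl rac-trans-2-hydroxy-6-methyl-4-oxocyclohex-2-ene-1-carbothioate | O=C1C[C@H](C)[C@@H](C(=O)SC(C)(C)C)C(O)=C1
F11 | step 9 | S-tert-butyl rac-trans-3-[(benzyloxy)methyl]-2-hydroxy-6-methyl-4-oxocyclohex-2-ene-1-carbothioate | O=C1C[C@H](C)[C@@H](C(=O)SC(C)(C)C)C(O)=C1COCc1ccccc1
F12 | step 6 | allyl 2-(benzyloxy)-4,5-bis(methoxymethoxy)-3-methylbenzoate | Cc1c(OCOC)c(OCOC)cc(C(=O)OCC=C)c1OCc1ccccc1
F13 | step 6 | allyl 2-(benzyloxy)-6-formyl-4,5-bis(methoxymethoxy)-3-methylbenzoate | Cc1c(OCOC)c(OCOC)c(C=O)c(C(=O)OCC=C)c1OCc1ccccc1
F14 | step 15 | racemic form of 26 | COc1cc(C)c2c(c1CO)Oc1c(c(C)c(O)c3c1C(O)OC3=O)OC2=O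
F15 | step 15 | (R)-benzyl acetal of 26 with free A6 CH2OH and B4 OH | COc1cc(C)c2c(c1CO)Oc1c(c(C)c(O)c3c1[C@H](OCc1ccccc1)OC3=O)OC2=O
A1 | alternative 1 | 3-methylcyclobut-2-en-1-one | CC1=CC(=O)C1
A2 | alternative 1 | aryl ynol ether of ring B (B1 O–C≡C–CH2OBn, B2 OMOM, B4 OBn, B5 CO2t-Bu, B6 CH(OMe)2) | O(C#CCOCc1ccccc1)c1c(OCOC)c(C)c(OCc2ccccc2)c(C(=O)OC(C)(C)C)c1C(OC)OC
A3 | alternative 1 | diaryl ether with ring A as the A1 phenol, position A4 unsubstituted | Oc1cc(C)cc(Oc2c(OCOC)c(C)c(OCc3ccccc3)c(C(=O)OC(C)(C)C)c2C(OC)OC)c1COCc1ccccc1
A4 | alternative 2 | depsidone aldehyde with bromine at B5 | COc1cc(C)c2c(c1COCc1ccccc1)Oc1c(c(C)c(OCc3ccccc3)c(Br)c1C=O)OC2=O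
A5 | alternative 2 | depsidone with ring D as the (R) O-benzyl acetal (same structure as 25) | COc1cc(C)c2c(c1COCc1ccccc1)Oc1c(c(C)c(OCc3ccccc3)c3c1[C@H](OCc1ccccc1)OC3=O)OC2=O
A6 | alternative 3 | allyl 4-methoxy-6-methyl-2-[(trifluoromethylsulfonyl)oxy]-3-(trimethylsilyl)benzoate | COc1cc(C)c(C(=O)OCC=C)c(OS(=O)(=O)C(F)(F)F)c1[Si](C)(C)C
A7 | alternative 3 | ring B phenol (B1 OH, B2 O-allyl, B4 OBn, B5 CO2t-Bu, B6 CH(OMe)2) | Oc1c(OCC=C)c(C)c(OCc2ccccc2)c(C(=O)OC(C)(C)C)c1C(OC)OC
A8 | alternative 3 | diaryl ether with a carboxylic acid at position A6 | COc1cc(C)c(C(=O)OCC=C)c(Oc2c(OCC=C)c(C)c(OCc3ccccc3)c(C(=O)OC(C)(C)C)c2C(OC)OC)c1C(=O)O
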